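**Retrosynthetic overview**

- The target is reached from its (3S)-tris-MOM ether by acid removal of the three MOM groups; C3 is the only stereocentre.
- The strategy rests on ring C: C2 is an unsubstituted O–CH2, and C3 (alpha to the C4 ketone, carrying ring B) is the sole stereocentre. Cutting O1–C2 gives a 2-aryl enone (C2=C3–C4=O) with a free C8a–OH, so one oxa-Michael closure with catalyst-controlled protonation at C3 should build ring C and the stereocentre together.
- The enone is cut at C3–C4: a ring A aldehyde (the C4 carbon) adds a 1-arylvinyllithium made from the ring B methyl ketone (Shapiro). Oxidation and unmasking of the C8a oxygen (TBS ether) follow.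
- Ring A comes from phloroglucinol: the prenyl group is placed between two MOM ethers by ortho-lithiation of the TIPS-blocked symmetric phenol, and ortho-formylation of the symmetric phenol then leaves the free OH next to C8–H. Ring B comes from 2-bromoresorcinol: C-acetylation, chelation-based MOM/methyl differentiation, and Suzuki coupling with the (E)-alkenylboronate of 3-methylbut-1-yne.
- Ring order: rings A and B are brought in as arenes; ring C is the only ring formed, in step 16.

Key step: step 16

Remark: the squaramide pseudo-enantiomer taken is whichever protonates the face of the C3 enolate that gives (3S).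

**Route**

Step 1
Reactants: 1 phloroglucinol (benzene-1,3,5-triol)
Product: 2 3,5-bis(methoxymethoxy)phenol
Conditions: MOMCl (2.0 equiv), i-Pr2NEt, DMF, 0 °C to rt; chromatography
Reagents that add atoms: chloromethyl methyl ether, COCCl
Why: O-alkylation of the phenoxide (Williamson type) on three equivalent hydroxyls raises no regiochemical question, and with two equivalents the bis-ether should be the main component of the statistical mixture and is separated from the mono- and tris-ethers.

Step 2
Reactants: 2 3,5-bis(methoxymethoxy)phenol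
Product: 3 [3,5-bis(methoxymethoxy)phenoxy]tri(propan-2-yl)silane
Conditions: TIPSCl, imidazole, DMF, rt
Reagents that add atoms: chlorotri(propan-2-yl)silane, CC(C)[Si](Cl)(C(C)C)C(C)C
Why: Silylation of the remaining phenol gives a bulky, non-coordinating ether that shields its two ortho positions in the following metalation.

Step 3
Reactants: 3 [3,5-bis(methoxymethoxy)phenoxy]tri(propan-2-yl)silane; 4 prenyl bromide (1-bromo-3-methylbut-2-ene)
Product: 6 [3,5-bis(methoxymethoxy)-4-(3-methylbut-2-enyl)phenoxy]tri(propan-2-yl)silane, via aryllithium 5 (not isolated)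
Conditions: n-BuLi (1.1 equiv), THF, 0 °C; then CuBr·SMe2 (10 mol%), 4, −78 to 0 °C
Reagents that add atoms: none
Why: Directed ortho-metalation should take place only at the carbon flanked by two coordinating MOM ethers, and copper-catalysed SN2 allylation of the aryllithium with prenyl bromide gives the linear prenyl arene.

Step 4
Reactants: 6 [3,5-bis(methoxymethoxy)-4-(3-methylbut-2-enyl)phenoxy]tri(propan-2-yl)silane
Product: 7 3,5-bis(methoxymethoxy)-4-(3-methylbut-2-enyl)phenol
Conditions: TBAF, AcOH, THF, 0 °C to rt
Reagents that add atoms: none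
Why: Fluoride-mediated desilylation cleaves the aryl Si–O bond selectively, the MOM ethers and the prenyl group being inert, and returns a C2-symmetric phenol.

Step 5
Reactants: 7 3,5-bis(methoxymethoxy)-4-(3-methylbut-2-enyl)phenol
Product: 8 6-hydroxy-2,4-bis(methoxymethoxy)-3-(3-methylbut-2-enyl)benzaldehyde
Conditions: MgCl2, Et3N, (CH2O)n, THF, reflux; dilute acid work-up
Reagents that add atoms: paraformaldehyde (formaldehyde), C=O
Why: In the Casnati–Skattebøl ortho-formylation the magnesium phenoxide delivers formaldehyde to an ortho carbon and a second formaldehyde oxidises the benzylic alkoxide by hydride transfer; the two ortho positions are equivalent, so one aldehyde should form, with the free OH next to the only aryl C–H.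

Step 6
Reactants: 8 6-hydroxy-2,4-bis(methoxymethoxy)-3-(3-methylbut-2-enyl)benzaldehyde
Product: 9 6-[tert-butyl(dimethyl)silyl]oxy-2,4-bis(methoxymethoxy)-3-(3-methylbut-2-enyl)benzaldehyde
Conditions: TBSCl, imidazole, DMF, rt
Reagents that add atoms: tert-butyl(chloro)dimethylsilane, CC(C)(C)[Si](C)(C)Cl
Why: Silylation of the chelated phenol masks the future O1 as the only protecting group that fluoride removes while the three MOM ethers stay.

Step 7
Reactants: 10 2-bromoresorcinol (2-bromobenzene-1,3-diol)
Product: 11 1-(3-bromo-2,4-dihydroxyphenyl)ethanone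
Conditions: AcOH, BF3·OEt2, 80 °C; aq. NaOAc work-up
Reagents that add atoms: acetic acid, CC(=O)O
Why: Friedel–Crafts (Nencki-type) C-acetylation can only occur at C4/C6, the two symmetry-equivalent positions ortho and para to the hydroxyls, so a single ketone should result with the bromine between the two oxygens.

Step 8
Reactants: 11 1-(3-bromo-2,4-dihydroxyphenyl)ethanone
Product: 12 1-[3-bromo-2-hydroxy-4-(methoxymethoxy)phenyl]ethanone
Conditions: MOMCl (1.1 equiv), K2CO3, acetone, 0 °C to rt
Reagents that add atoms: chloromethyl methyl ether, COCCl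
Why: O-alkylation should be selective for the more acidic, non-chelated 4-OH because the 2-OH is held in a hydrogen bond to the acetyl oxygen.

Step 9
Reactants: 12 1-[3-bromo-2-hydroxy-4-(methoxymethoxy)phenyl]ethanone
Product: 13 1-[3-bromo-2-methoxy-4-(methoxymethoxy)phenyl]ethanone
Conditions: MeI, K2CO3, DMF, 50 °C
Reagents that add atoms: iodomethane, CI
Why: Williamson methylation of the remaining chelated phenol under more forcing conditions installs the 2'-methoxy group, which is the only oxygen left to alkylate.

Step 10
Reactants: 14 3-methylbut-1-yne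
Product: 15 4,4,5,5-tetramethyl-2-[(E)-3-methylbut-1-enyl]-1,3,2-dioxaborolane
Conditions: pinacolborane, Cp2Zr(H)Cl (5 mol%), Et3N (10 mol%), neat, sealed tube, 60 °C
Reagents that add atoms: pinacolborane, B1OC(C)(C)C(C)(C)O1
Why: Zirconium-catalysed hydroboration of the terminal alkyne is a syn, anti-Markovnikov addition and should give the (E)-alkenylboronate only.

Step 11
Reactants: 13 1-[3-bromo-2-methoxy-4-(methoxymethoxy)phenyl]ethanone; 15 4,4,5,5-tetramethyl-2-[(E)-3-methylbut-1-enyl]-1,3,2-dioxaborolane
Product: 16 1-[2-methoxy-4-(methoxymethoxy)-3-[(E)-3-methylbut-1-enyl]phenyl]ethanone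
Conditions: Pd(OAc)2 (3 mol%), SPhos (6 mol%), K3PO4, toluene/H2O, 80 °C
Reagents that add atoms: none
Why: Suzuki–Miyaura coupling with a bulky biarylphosphine on zerovalent palladium handles the di-ortho-alkoxy aryl bromide and transfers the alkenyl group with retention of the (E) geometry.

Step 12
Reactants: 16 1-[2-methoxy-4-(methoxymethoxy)-3-[(E)-3-methylbut-1-enyl]phenyl]ethanone
Product: 17 N'-[(E)-1-[2-methoxy-4-(methoxymethoxy)-3-[(E)-3-methylbut-1-enyl]phenyl]ethylidene]-2,4,6-tri(propan-2-yl)benzenesulfonohydrazide
Conditions: 2,4,6-triisopropylbenzenesulfonohydrazide, PPTS (5 mol%), THF, 4 Å MS, rt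
Reagents that add atoms: 2,4,6-tri(propan-2-yl)benzenesulfonohydrazide, CC(C)c1cc(C(C)C)c(S(=O)(=O)NN)c(C(C)C)c1
Why: Condensation of the methyl ketone with the sulfonyl hydrazide gives the hydrazone, expected mainly as the isomer with the sulfonamide nitrogen syn to the methyl group, as the Shapiro reaction requires.

Step 13
Reactants: 17 the trisylhydrazone of step 12; 9 6-[tert-butyl(dimethyl)silyl]oxy-2,4-bis(methoxymethoxy)-3-(3-methylbut-2-enyl)benzaldehyde
Product: 19 racemic 1-[6-[tert-butyl(dimethyl)silyl]oxy-2,4-bis(methoxymethoxy)-3-(3-methylbut-2-enyl)phenyl]-2-[2-methoxy-4-(methoxymethoxy)-3-[(E)-3-methylbut-1-enyl]phenyl]prop-2-en-1-ol, via 1-arylvinyllithium 18 (not isolated)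
Conditions: n-BuLi (2.1 equiv), THF, −78 to 0 °C; then 9, −78 °C; sat. NH4Cl at −78 °C
Reagents that add atoms: none
Why: In the Shapiro reaction the N,C-dianion loses sulfinate and dinitrogen to give the 1-arylvinyllithium, which adds 1,2 to the non-enolisable aldehyde to form the C3–C4 bond; the cold quench is meant to prevent O-to-O silyl migration, and the carbinol centre is formed racemic and is removed in the next step.

Step 14
Reactants: 19 the racemic allylic alcohol of step 13
Product: 20 1-[6-[tert-butyl(dimethyl)silyl]oxy-2,4-bis(methoxymethoxy)-3-(3-methylbut-2-enyl)phenyl]-2-[2-methoxy-4-(methoxymethoxy)-3-[(E)-3-methylbut-1-enyl]phenyl]prop-2-en-1-one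
Conditions: Dess–Martin periodinane, NaHCO3, CH2Cl2, 0 °C to rt
Reagents that add atoms: none
Why: Dess–Martin oxidation of the benzylic, allylic alcohol under bicarbonate buffering gives the 2-aryl enone without touching the acetals, the silyl ether or the two side-chain alkenes.

Step 15
Reactants: 20 the O-TBS enone of step 14
Product: 21 1-[2-hydroxy-4,6-bis(methoxymethoxy)-5-(3-methylbut-2-enyl)phenyl]-2-[2-methoxy-4-(methoxymethoxy)-3-[(E)-3-methylbut-1-enyl]phenyl]prop-2-en-1-one
Conditions: HF·pyridine, pyridine, THF, 0 °C; cold pH 5 buffer work-up; crude used at once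
Reagents that add atoms: none
Why: Acid-buffered fluoride desilylation frees the phenol in a medium where it stays protonated and hydrogen-bonded to the ketone, so it should not add to the enone before the chiral catalyst is present.

Step 16
Reactants: 21 the free-phenol enone of step 15
Product: 22 (3S)-3-[2-methoxy-4-(methoxymethoxy)-3-[(E)-3-methylbut-1-enyl]phenyl]-5,7-bis(methoxymethoxy)-6-(3-methylbut-2-enyl)-2,3-dihydrochromen-4-one
Conditions: quinine- or quinidine-derived 9-epi squaramide 3-{[3,5-bis(trifluoromethyl)phenyl]amino}-4-[(6'-methoxycinchonan-9-yl)amino]cyclobut-3-ene-1,2-dione (10 mol%) of the series that gives the (3S) product, toluene, 4 Å MS, −40 °C; cold filtration through silica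
Reagents that add atoms: none
Why: Proposed new method: the squaramide NH pair hydrogen-bonds the C4 carbonyl while the quinuclidine nitrogen takes the proton of the chelated C8a–OH, the phenoxide adds to the terminal CH2 to form O1–C2, and the resulting C3=C4 enolate is protonated at C3 by the quinuclidinium held on one face of the ion pair. The closest known reaction types are the cinchona thiourea- or squaramide-catalysed intramolecular oxa-Michael closure to flavanones and the conjugate addition–enantioselective protonation of 2-substituted acrylates and enones under such catalysts; an oxygen nucleophile closing a ring with protonation as the stereodetermining event has not been shown. Ring C closes in the 6-endo-trig mode, the only mode open because the beta carbon is the terminal methylene. The single stereocentre C3 is controlled by the catalyst alone, since the substrate is achiral. The step needs enantioface selectivity in the proton transfer and regioselectivity in the O-attack, and the latter is fixed by the substrate because only the oxygen next to C8–H is free while the oxygen next to the prenyl group is a MOM ether. Low temperature, a non-polar solvent and removal of the catalyst before warming are meant to hold back the uncatalysed closure and base-mediated epimerisation of the product.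

Step 17
Reactants: 22 the (3S)-tris-MOM isoflavanone of step 16
Product: 23 (3S)-5,7-dihydroxy-3-[4-hydroxy-2-methoxy-3-[(E)-3-methylbut-1-enyl]phenyl]-6-(3-methylbut-2-enyl)-2,3-dihydrochromen-4-one
Conditions: HCl (about 1 M, from AcCl in MeOH), MeOH/THF, 0 °C to rt, stopped at full conversion
Reagents that add atoms: none
Why: Acid-catalysed acetal exchange with methanol releases the three phenols as dimethoxymethane is formed, under conditions mild enough that the C3–H centre, the prenyl group and the styrenyl side chain should survive.

**Compound list**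

1 | phloroglucinol | Oc1cc(O)cc(O)c1 | starting material
2 | 3,5-bis(methoxymethoxy)phenol | COCOc1cc(O)cc(OCOC)c1 | intermediate
3 | [3,5-bis(methoxymethoxy)phenoxy]tri(propan-2-yl)silane | COCOc1cc(O[Si](C(C)C)(C(C)C)C(C)C)cc(OCOC)c1 | intermediate
4 | prenyl bromide | CC(C)=CCBr | starting material
5 | [2,6-bis(methoxymethoxy)-4-[tri(propan-2-yl)silyloxy]phenyl]lithium | [Li]c1c(OCOC)cc(O[Si](C(C)C)(C(C)C)C(C)C)cc1OCOC | intermediate
6 | [3,5-bis(methoxymethoxy)-4-(3-methylbut-2-enyl)phenoxy]tri(propan-2-yl)silane | COCOc1cc(O[Si](C(C)C)(C(C)C)C(C)C)cc(OCOC)c1CC=C(C)C | intermediate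
7 | 3,5-bis(methoxymethoxy)-4-(3-methylbut-2-enyl)phenol | COCOc1cc(O)cc(OCOC)c1CC=C(C)C | intermediate
8 | 6-hydroxy-2,4-bis(methoxymethoxy)-3-(3-methylbut-2-enyl)benzaldehyde | O=Cc1c(O)cc(OCOC)c(CC=C(C)C)c1OCOC | intermediate
9 | 6-[tert-butyl(dimethyl)silyl]oxy-2,4-bis(methoxymethoxy)-3-(3-methylbut-2-enyl)benzaldehyde | O=Cc1c(O[Si](C)(C)C(C)(C)C)cc(OCOC)c(CC=C(C)C)c1OCOC | intermediate
10 | 2-bromoresorcinol | Oc1cccc(O)c1Br | starting material
11 | 1-(3-bromo-2,4-dihydroxyphenyl)ethanone | CC(=O)c1ccc(O)c(Br)c1O | intermediate
12 | 1-[3-bromo-2-hydroxy-4-(methoxymethoxy)phenyl]ethanone | CC(=O)c1ccc(OCOC)c(Br)c1O | intermediate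
13 | 1-[3-bromo-2-methoxy-4-(methoxymethoxy)phenyl]ethanone | CC(=O)c1ccc(OCOC)c(Br)c1OC | intermediate
14 | 3-methylbut-1-yne | CC(C)C#C | starting material
15 | 4,4,5,5-tetramethyl-2-[(E)-3-methylbut-1-enyl]-1,3,2-dioxaborolane | CC(C)/C=C/B1OC(C)(C)C(C)(C)O1 | intermediate
16 | 1-[2-methoxy-4-(methoxymethoxy)-3-[(E)-3-methylbut-1-enyl]phenyl]ethanone | CC(=O)c1ccc(OCOC)c(/C=C/C(C)C)c1OC | intermediate
17 | 2,4,6-triisopropylbenzenesulfonyl hydrazone of 16, (E) at C=N | C/C(=N\NS(=O)(=O)c1c(C(C)C)cc(C(C)C)cc1C(C)C)c1ccc(OCOC)c(/C=C/C(C)C)c1OC | intermediate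
18 | [1-[2-methoxy-4-(methoxymethoxy)-3-[(E)-3-methylbut-1-enyl]phenyl]ethenyl]lithium | [Li]C(=C)c1ccc(OCOC)c(/C=C/C(C)C)c1OC | intermediate
19 | racemic silyl-protected allylic alcohol (carbinol centre unassigned) | C=C(C(O)c1c(O[Si](C)(C)C(C)(C)C)cc(OCOC)c(CC=C(C)C)c1OCOC)c1ccc(OCOC)c(/C=C/C(C)C)c1OC | intermediate
20 | O-TBS 2-aryl enone | C=C(C(=O)c1c(O[Si](C)(C)C(C)(C)C)cc(OCOC)c(CC=C(C)C)c1OCOC)c1ccc(OCOC)c(/C=C/C(C)C)c1OC | intermediate
21 | free-phenol 2-aryl enone (key-step precursor) | C=C(C(=O)c1c(O)cc(OCOC)c(CC=C(C)C)c1OCOC)c1ccc(OCOC)c(/C=C/C(C)C)c1OC | intermediate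
22 | (3S)-tris-MOM isoflavanone (key-step product) | COc1c([C@H]2COc3cc(OCOC)c(CC=C(C)C)c(OCOC)c3C2=O)ccc(OCOC)c1/C=C/C(C)C | intermediate
23 | (3S)-5,7-dihydroxy-3-[4-hydroxy-2-methoxy-3-[(E)-3-methylbut-1-enyl]phenyl]-6-(3-methylbut-2-enyl)-2,3-dihydrochromen-4-one | COc1c([C@H]2COc3cc(O)c(CC=C(C)C)c(O)c3C2=O)ccc(O)c1/C=C/C(C)C | target

**Step count**

Total: 17 steps. Longest linear sequence: 11 steps (steps 1–6, then 13–17); the ring B branch (steps 7–9, 11, 12, then 13–17) has 10.

**Steps most likely to fail**

1. Step 16. The proton transfer to C3 may show poor facial selectivity, or the uncatalysed closure may outrun the catalyst and give racemic material. The fallback sets out from 21 and closes ring C with catalytic Et3N in CH2Cl2 at 0 °C, the known base-mediated oxa-Michael route to isoflavanones, to give the racemic tris-MOM isoflavanone F1. F1 is resolved by preparative HPLC on a cellulose tris(3,5-dimethylphenylcarbamate) phase. The (3S) fraction is 22, where the route is rejoined. The (3R)-tris-MOM isoflavanone F2 is equilibrated back to F1 with catalytic DBU in toluene and recycled.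

2. Step 15. The phenol, once freed in the presence of the enone, may close ring C during desilylation or work-up and so deliver racemic product before the catalyst is added. The fallback sets out from 19 and removes the silyl group at the alcohol stage, where no Michael acceptor is present (TBAF, AcOH, THF, 0 °C), to give the phenolic allylic alcohol F3. The benzylic, allylic alcohol of F3 is then oxidised with activated MnO2 in CH2Cl2 at 0 °C, a neutral heterogeneous oxidant. Filtration gives a solution of 21, which is taken straight into step 16.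

3. Step 17. Prolonged protic acid may epimerise C3 through the enol, cyclise the prenyl group onto a flanking phenol, or add methanol to the styrenyl side chain. The fallback sets out from 22 and replaces solvolysis by silyl transfer: TESOTf and 2,2'-bipyridyl in CH2Cl2 at 0 °C convert the aryl MOM ethers into triethylsilyl ethers without free Brønsted acid, giving the (3S)-tris-TES ether F4. The silyl groups of F4 are then removed with Et3N·3HF in THF at 0 °C to give 23.

**Further compounds**

F1 | step 16 | racemic tris-MOM isoflavanone | COc1c(C2COc3cc(OCOC)c(CC=C(C)C)c(OCOC)c3C2=O)ccc(OCOC)c1/C=C/C(C)C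
F2 | step 16 | (3R)-tris-MOM isoflavanone | COc1c([C@@H]2COc3cc(OCOC)c(CC=C(C)C)c(OCOC)c3C2=O)ccc(OCOC)c1/C=C/C(C)C
F3 | step 15 | racemic 1-[6-hydroxy-2,4-bis(methoxymethoxy)-3-(3-methylbut-2-enyl)phenyl]-2-[2-methoxy-4-(methoxymethoxy)-3-[(E)-3-methylbut-1-enyl]phenyl]prop-2-en-1-ol | C=C(C(O)c1c(O)cc(OCOC)c(CC=C(C)C)c1OCOC)c1ccc(OCOC)c(/C=C/C(C)C)c1OC
F4 | step 17 | (3S)-tris(triethylsilyl) ether of the target | COc1c([C@H]2COc3cc(O[Si](CC)(CC)CC)c(CC=C(C)C)c(O[Si](CC)(CC)CC)c3C2=O)ccc(O[Si](CC)(CC)CC)c1/C=C/C(C)C
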